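**Retrosynthetic overview**

1. Locants follow flavanone numbering. In the side chain, C1'' is the benzylic CH2 on C8, C2'' the stereocentre, C3'' the isopropenyl carbon, and C4''–C6'' the prenyl arm. The last cuts are the two MOM ethers and then the C2–C1' bond. Ring B arrives by catalyst-controlled asymmetric 1,4-arylation of an 8-lavandulylchromone, so the labile C2 centre is made only after every hot or acidic step.
2. The key cut is C1''–C2''. The whole chain is made in one flask from a chromone-8-carbaldehyde 2-nitrobenzenesulfonylhydrazone and an achiral (E)-2,6-dimethylhepta-2,5-dienylboron reagent, by diol-catalysed allylboration followed by spontaneous loss of sulfinate and N2.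
3. The enabling feature is the homoallylic array C8(ring A)–C1''H2–C2''H–C3''(CH3)=CH2. C1'' is benzylic and ortho to O7, so it can be carried at the aldehyde level and introduced ortho to the free 7-OH. C2'' is allylic to C3''=CH2, so it is the γ-carbon of a 2-methylallylboron unit. The transient C1''–N stereocentre relays the catalyst's chirality to C2'' through a chair and is then erased.
4. Ring order: ring A is bought with its oxygen pattern, and the 6'-OMe leaves only one phenol ortho to the acetyl group, so ring C can close in one direction only. Ring C is closed first, as the aromatic pyranone. Ring B is attached last, which turns ring C into the dihydropyranone.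
5. The boron reagent comes from propargyl alcohol, AlMe3 and prenyl chloride (E geometry from syn-carboalumination), followed by allylic borylation.

Key step: step 7

Assumption: the (S)-diol in step 7 is taken to leave the Re face of C1'' open, and the (S)-diphosphine in step 10 the Re face of C2 (the latter by analogy with the parent chromone); if a model run shows the opposite sense, the antipodal ligand is used and nothing else changes.

**Route**

Step 1
Reactants: 1 1-(2,4-dihydroxy-6-methoxyphenyl)ethan-1-one
Product: 3 7-hydroxy-5-methoxy-4H-chromen-4-one, via 4-ethoxychromenylium perchlorate 2 (not isolated)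
Conditions: HC(OEt)3, 70% HClO4, 25 °C; then H2O, 90 °C
Reagents that add atoms: triethyl orthoformate CCOC(OCC)OCC; water O
Why: Orthoformate–perchloric acid chromone synthesis, in which the acetyl CH3 is formylated at the enol stage and the only phenol ortho to the acetyl group (the other ortho position carries OMe) closes ring C to salt 2, which hot water hydrolyses to the pyranone; no stereocentre is formed.

Step 2
Reactants: 3 7-hydroxy-5-methoxy-4H-chromen-4-one
Product: 4 7-hydroxy-5-methoxy-4-oxo-4H-chromene-8-carbaldehyde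
Conditions: hexamethylenetetramine, AcOH, 100 °C; then 3 M aq HCl, 70 °C
Reagents that add atoms: hexamethylenetetramine C1N2CN3CN1CN(C2)C3; water O
Why: Duff reaction, in which the hexamine-derived iminium ion attacks ortho to the free 7-OH, C8 (para to the 5-OMe and on the C7–C8 bond of higher double-bond character in 7-hydroxybenzopyranones) should be preferred over C6, and internal hydride transfer plus hydrolysis give the aldehyde carbon that becomes C1''.

Step 3
Reactants: 4 7-hydroxy-5-methoxy-4-oxo-4H-chromene-8-carbaldehyde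
Product: 5 5-methoxy-7-(methoxymethoxy)-4-oxo-4H-chromene-8-carbaldehyde
Conditions: MOMCl, i-Pr2NEt, CH2Cl2, 0 to 25 °C
Reagents that add atoms: chloromethyl methyl ether COCCl
Why: O-alkylation of the acidic, hydrogen-bonded 7-OH, whose cap keeps the phenol off boron in step 7 and off rhodium in step 10.

Step 4
Reactants: 5 5-methoxy-7-(methoxymethoxy)-4-oxo-4H-chromene-8-carbaldehyde
Product: 6 N'-[(E)-{5-methoxy-7-(methoxymethoxy)-4-oxo-4H-chromen-8-yl}methylidene]-2-nitrobenzenesulfonohydrazide
Conditions: 2-nitrobenzenesulfonohydrazide (1.0 equiv), MeCN, 0 to 25 °C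
Reagents that add atoms: 2-nitrobenzenesulfonohydrazide NNS(=O)(=O)c1ccccc1[N+](=O)[O-]
Why: Hydrazone condensation at the aldehyde, which is much faster than attack of the weakly nucleophilic sulfonylhydrazide at C2 of the pyranone and gives the E isomer for steric reasons.

Step 5
Reactants: 7 prop-2-yn-1-ol; 8 1-chloro-3-methylbut-2-ene (prenyl chloride)
Product: 10 (2E)-2,6-dimethylhepta-2,5-dien-1-ol, via E-alkenylalane 9 (not isolated)
Conditions: AlMe3 (3 equiv), Cp2ZrCl2 (0.25 equiv), CH2Cl2, 0 to 25 °C; then 8, Pd(PPh3)4 (5 mol %), THF, 25 °C; aq work-up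
Reagents that add atoms: trimethylaluminium C[Al](C)C
Why: Negishi zirconium-catalysed carboalumination adds CH3 and Al syn across the alkyne with Al on the terminal carbon, and the palladium-catalysed alkenyl–allyl coupling of 9 at the primary carbon of prenyl chloride goes with retention, which fixes the E alkene.

Step 6
Reactants: 10 (2E)-2,6-dimethylhepta-2,5-dien-1-ol
Product: 11 [(2E)-2,6-dimethylhepta-2,5-dien-1-yl]boronic acid
Conditions: B2(OH)4 (1.2 equiv), [Pd(MeCN)4](BF4)2 (1 mol %), MeOH, 25 °C, Ar; precipitation with degassed brine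
Reagents that add atoms: tetrahydroxydiboron OB(O)B(O)O
Why: Palladium-catalysed borylation of an allylic alcohol through an η3-allylpalladium intermediate, with boron delivered to the primary terminus and the E geometry retained.

Step 7
Reactants: 6 N'-[(E)-{5-methoxy-7-(methoxymethoxy)-4-oxo-4H-chromen-8-yl}methylidene]-2-nitrobenzenesulfonohydrazide; 11 [(2E)-2,6-dimethylhepta-2,5-dien-1-yl]boronic acid
Product: 15 5-methoxy-7-(methoxymethoxy)-8-[(2R)-5-methyl-2-(prop-1-en-2-yl)hex-4-en-1-yl]-4H-chromen-4-one, via diisopropyl allylboronate 12 (not isolated), via syn-sulfonylhydrazide adduct 13 (not isolated), via benzylic diazene 14 (not isolated)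
Conditions: 11, i-PrOH (4 equiv), 3 Å MS, PhMe, 25 °C; then 6, (S)-3,3'-Ph2-BINOL (15 mol %), −10 °C; then 25 °C; aq work-up
Reagents that add atoms: none
Why: Proposed new method: the chiral diol exchanges onto boron of 12, the resulting Lewis-acidic boronate binds the imine nitrogen of E-hydrazone 6, and the allyl unit is handed over through a closed six-membered Zimmerman–Traxler chair in which its γ-carbon (future C2'') bonds to C1'' while the C=C moves to become the C3''=CH2 isopropenyl group, giving 13; on warming 13 loses 2-nitrobenzenesulfinic acid to the monoalkyl diazene 14, which expels N2 by a radical chain through the C1'' benzylic radical and leaves C1''H2, so the activating group removes itself in the same flask. The closest known reaction types are the biphenol-catalysed allylboration of sulfonylhydrazones in the traceless Petasis borono-Mannich reaction (where the diazene is propargylic and collapses by retro-ene), the syn-selective addition of E-allylboronic acids to acylhydrazones and the reductive coupling of aldehyde sulfonylhydrazones with organolithium reagents; new is their union on an aryl aldehyde hydrazone with a γ-substituted 2-methylallylboron reagent. No ring is closed. Two stereocentres form: C1'' (R) is set by the diol, which leaves the Re face of the C=N carbon open, and C2'' is set relative to it by the chair, in which the E-hydrazone holds ring A axial and the E-alkene holds the prenyl CH2 equatorial (syn adduct), so that after the C1'' centre is erased the surviving centre is 2''R. C2'' never lies next to a cation or a quinone methide, and the C1'' radical has only three-membered, four-membered or 5-endo closures in reach, so the centre should not be scrambled. The step needs C=N over C4=O and C2=C3 chemoselectivity (secured by the vinylogous-ester character of the pyranone), γ over α regioselectivity (secured by the closed transition state) and a slow uncatalysed addition (secured by the isopropyl ester 12, the low temperature and the MOM cap that keeps O7 off boron).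

Step 8
Reactants: 16 2-bromo-5-methoxyphenol
Product: 17 1-bromo-4-methoxy-2-(methoxymethoxy)benzene
Conditions: MOMCl, i-Pr2NEt, CH2Cl2, 0 to 25 °C
Reagents that add atoms: chloromethyl methyl ether COCCl
Why: O-alkylation of the phenol, giving a small base-stable cap that tolerates butyllithium and adds little bulk next to boron.

Step 9
Reactants: 17 1-bromo-4-methoxy-2-(methoxymethoxy)benzene
Product: 19 [4-methoxy-2-(methoxymethoxy)phenyl]boronic acid, via aryllithium 18 (not isolated)
Conditions: n-BuLi, THF, −78 °C; B(Oi-Pr)3, −78 to 25 °C; dilute aq HCl to pH 5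
Reagents that add atoms: triisopropyl borate CC(C)OB(OC(C)C)OC(C)C; water O
Why: Bromine–lithium exchange fixes boron para to OMe and ortho to OMOM (direct lithiation would go between the two oxygens), and the aryllithium is trapped by the borate ester and hydrolysed.

Step 10
Reactants: 15 5-methoxy-7-(methoxymethoxy)-8-[(2R)-5-methyl-2-(prop-1-en-2-yl)hex-4-en-1-yl]-4H-chromen-4-one; 19 [4-methoxy-2-(methoxymethoxy)phenyl]boronic acid
Product: 20 (2S)-5-methoxy-7-(methoxymethoxy)-2-[4-methoxy-2-(methoxymethoxy)phenyl]-8-[(2R)-5-methyl-2-(prop-1-en-2-yl)hex-4-en-1-yl]-2,3-dihydro-4H-chromen-4-one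
Conditions: [Rh(OH)(cod)]2 (2.5 mol %), (S)-MeO-F12-BIPHEP (5.5 mol %), 19 (3 equiv), CH2Cl2/H2O 10:1, 25 °C
Reagents that add atoms: none
Why: Hayashi–Miyaura asymmetric 1,4-addition to a chromone, in which the arylrhodium species inserts into C2=C3 on the Re face of C2 left open by the (S)-biaryl diphosphine and water protonates the oxa-π-allylrhodium, so 2S is set by the catalyst independently of the remote C2'' centre, under neutral conditions that avoid retro-oxa-Michael opening and leave the unactivated alkenes alone.

Step 11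
Reactants: 20 (2S)-5-methoxy-7-(methoxymethoxy)-2-[4-methoxy-2-(methoxymethoxy)phenyl]-8-[(2R)-5-methyl-2-(prop-1-en-2-yl)hex-4-en-1-yl]-2,3-dihydro-4H-chromen-4-one
Product: 21 (2S)-7-hydroxy-2-(2-hydroxy-4-methoxyphenyl)-5-methoxy-8-[(2R)-5-methyl-2-(prop-1-en-2-yl)hex-4-en-1-yl]-2,3-dihydro-4H-chromen-4-one (target)
Conditions: NaHSO4·SiO2, CH2Cl2, 25 °C
Reagents that add atoms: none
Why: Acid-catalysed cleavage of the two phenolic MOM acetals on a weak heterogeneous acid, chosen so that neither the side-chain alkenes next to the freed 7-OH are protonated nor the C2–O1 bond is opened; both stereocentres are untouched.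

**Compound list**

1 | 1-(2,4-dihydroxy-6-methoxyphenyl)ethan-1-one | CC(=O)c1c(O)cc(O)cc1OC | starting material
2 | 4-ethoxy-7-hydroxy-5-methoxychromenylium perchlorate | CCOc1cc[o+]c2cc(O)cc(OC)c12.[O-]Cl(=O)(=O)=O | intermediate
3 | 7-hydroxy-5-methoxy-4H-chromen-4-one | O=c1ccoc2cc(O)cc(OC)c12 | intermediate
4 | 7-hydroxy-5-methoxy-4-oxo-4H-chromene-8-carbaldehyde | O=Cc1c(O)cc(OC)c2c1occc2=O | intermediate
5 | 5-methoxy-7-(methoxymethoxy)-4-oxo-4H-chromene-8-carbaldehyde | COCOc1cc(OC)c2c(c1C=O)occc2=O | intermediate
6 | N'-[(E)-{5-methoxy-7-(methoxymethoxy)-4-oxo-4H-chromen-8-yl}methylidene]-2-nitrobenzenesulfonohydrazide | COCOc1cc(OC)c2c(c1/C=N/NS(=O)(=O)c1ccccc1[N+](=O)[O-])occc2=O | intermediate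
7 | prop-2-yn-1-ol | C#CCO | starting material
8 | 1-chloro-3-methylbut-2-ene | CC(C)=CCCl | starting material
9 | [(1E)-3-(dimethylalumanyloxy)-2-methylprop-1-en-1-yl]dimethylalumane | C[Al](C)/C=C(\C)CO[Al](C)C | intermediate
10 | (2E)-2,6-dimethylhepta-2,5-dien-1-ol | OC/C(C)=C/CC=C(C)C | intermediate
11 | [(2E)-2,6-dimethylhepta-2,5-dien-1-yl]boronic acid | OB(O)C/C(C)=C/CC=C(C)C | intermediate
12 | diisopropyl [(2E)-2,6-dimethylhepta-2,5-dien-1-yl]boronate | CC(C)OB(C/C(C)=C/CC=C(C)C)OC(C)C | intermediate
13 | N'-{(1R,2S)-1-[5-methoxy-7-(methoxymethoxy)-4-oxo-4H-chromen-8-yl]-5-methyl-2-(prop-1-en-2-yl)hex-4-en-1-yl}-2-nitrobenzenesulfonohydrazide | C=C(C)[C@H](CC=C(C)C)[C@@H](NNS(=O)(=O)c1ccccc1[N+](=O)[O-])c1c(OCOC)cc(OC)c2c1occc2=O | intermediate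
14 | 8-[(1R,2S)-1-diazenyl-5-methyl-2-(prop-1-en-2-yl)hex-4-en-1-yl]-5-methoxy-7-(methoxymethoxy)-4H-chromen-4-one | C=C(C)[C@H](CC=C(C)C)[C@@H](N=N)c1c(OCOC)cc(OC)c2c1occc2=O | intermediate
15 | 5-methoxy-7-(methoxymethoxy)-8-[(2R)-5-methyl-2-(prop-1-en-2-yl)hex-4-en-1-yl]-4H-chromen-4-one | C=C(C)[C@H](CC=C(C)C)Cc1c(OCOC)cc(OC)c2c1occc2=O | intermediate
16 | 2-bromo-5-methoxyphenol | COc1ccc(Br)c(O)c1 | starting material
17 | 1-bromo-4-methoxy-2-(methoxymethoxy)benzene | COCOc1cc(OC)ccc1Br | intermediate
18 | [4-methoxy-2-(methoxymethoxy)phenyl]lithium | [Li]c1ccc(OC)cc1OCOC | intermediate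
19 | [4-methoxy-2-(methoxymethoxy)phenyl]boronic acid | COCOc1cc(OC)ccc1B(O)O | intermediate
20 | (2S)-5-methoxy-7-(methoxymethoxy)-2-[4-methoxy-2-(methoxymethoxy)phenyl]-8-[(2R)-5-methyl-2-(prop-1-en-2-yl)hex-4-en-1-yl]-2,3-dihydro-4H-chromen-4-one | C=C(C)[C@H](CC=C(C)C)Cc1c(OCOC)cc(OC)c2c1O[C@H](c1ccc(OC)cc1OCOC)CC2=O | intermediate
21 | (2S)-7-hydroxy-2-(2-hydroxy-4-methoxyphenyl)-5-methoxy-8-[(2R)-5-methyl-2-(prop-1-en-2-yl)hex-4-en-1-yl]-2,3-dihydro-4H-chromen-4-one | C=C(C)[C@H](CC=C(C)C)Cc1c(O)cc(OC)c2c1O[C@H](c1ccc(OC)cc1O)CC2=O | target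

**Step count**

Total step count: 11.
Longest linear sequence: 7 steps (1, 2, 3, 4, 7, 10, 11).

**Steps most likely to fail**

1. Step 7 (the proposed new method).
   - The addition may be slow, because C1'' is flanked by two ortho oxygen substituents and ring A must sit axial in the chair.
   - Uncatalysed addition of the boron reagent, leakage through a boat, or E/Z isomerisation of the hydrazone would each lower the facial fidelity at C2''.
   - The fallback uses known chemistry; it sets out from 5 and 11 and comes back at 15. Boronic acid 11 is esterified with pinacol (MgSO4, Et2O) to the (E)-allyl pinacol boronate F1. Aldehyde 5 is allylated with F1 under catalysis by (S)-TRIP hydrogen phosphate (5 mol %, toluene, −30 °C). This is an established chair-type allylboration with the aryl group equatorial, in which Si-face attack and the E alkene should give the anti (1S,2S)-homoallylic alcohol F2, with the same spatial arrangement at C2''. F2 is treated with 1,1'-thiocarbonyldiimidazole (DMAP, CH2Cl2, 40 °C) to give the imidazolylthiocarbonate F3. Barton–McCombie reduction (Bu3SnH, AIBN, toluene, 80 °C) then removes the oxygen through the C1'' radical to give 15.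

2. Step 10.
   - Insertion may be slow on the electron-rich chromone with an ortho-substituted boronic acid.
   - Protodeboronation and a second addition to the new ketone may compete.
   - The fallback sets out from 15 and 17 and comes back at 20. Chromone 15 is opened with aqueous NaOH in EtOH (attack at C2, retro-Claisen loss of formate) to the lavandulyl acetophenone F4. Bromide 17 is converted (n-BuLi, then DMF) into the benzaldehyde F5. Claisen–Schmidt condensation (KOH, EtOH, 25 °C) gives the chalcone F6. NaOAc in refluxing EtOH closes ring C by oxa-Michael addition to the flavanone epimeric at C2, F7. Kinetic resolution by Noyori-type transfer hydrogenation (Cp*RhCl[(R,R)-TsDPEN], HCO2H/Et3N, EtOAc, 25 °C) should reduce the (2R)-epimer to the cis-(2R,4R)-flavan-4-ol F8 and leave 20, which is separated by chromatography.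

3. Step 2.
   - Formylation may occur at C6 instead of C8, or at both positions.
   - The fallback sets out from 3 and comes back at 5. Phenol 3 is capped first (MOMCl, i-Pr2NEt, CH2Cl2) to the 7-MOM chromone F9. Iodination with N-iodosuccinimide in DMF goes para to the 5-alkoxy group on 5,7-dialkoxybenzopyranones and should give the 8-iodochromone F10. Palladium-catalysed reductive carbonylation (Pd(PPh3)4, CO 1 atm, Bu3SnH, THF, 50 °C) then installs the aldehyde to give 5.

**Further compounds**

F1 | step 7 | 2-[(2E)-2,6-dimethylhepta-2,5-dien-1-yl]-4,4,5,5-tetramethyl-1,3,2-dioxaborolane | CC(C)=CC/C=C(\C)CB1OC(C)(C)C(C)(C)O1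
F2 | step 7 | 8-[(1S,2S)-1-hydroxy-5-methyl-2-(prop-1-en-2-yl)hex-4-en-1-yl]-5-methoxy-7-(methoxymethoxy)-4H-chromen-4-one | C=C(C)[C@H](CC=C(C)C)[C@H](O)c1c(OCOC)cc(OC)c2c1occc2=O
F3 | step 7 | O-{(1S,2S)-1-[5-methoxy-7-(methoxymethoxy)-4-oxo-4H-chromen-8-yl]-5-methyl-2-(prop-1-en-2-yl)hex-4-en-1-yl} 1H-imidazole-1-carbothioate | C=C(C)[C@H](CC=C(C)C)[C@H](OC(=S)n1ccnc1)c1c(OCOC)cc(OC)c2c1occc2=O
F4 | step 10 | 1-{2-hydroxy-6-methoxy-4-(methoxymethoxy)-3-[(2R)-5-methyl-2-(prop-1-en-2-yl)hex-4-en-1-yl]phenyl}ethan-1-one | C=C(C)[C@H](CC=C(C)C)Cc1c(OCOC)cc(OC)c(C(C)=O)c1O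
F5 | step 10 | 4-methoxy-2-(methoxymethoxy)benzaldehyde | COCOc1cc(OC)ccc1C=O
F6 | step 10 | (2E)-1-{2-hydroxy-6-methoxy-4-(methoxymethoxy)-3-[(2R)-5-methyl-2-(prop-1-en-2-yl)hex-4-en-1-yl]phenyl}-3-[4-methoxy-2-(methoxymethoxy)phenyl]prop-2-en-1-one | C=C(C)[C@H](CC=C(C)C)Cc1c(OCOC)cc(OC)c(C(=O)/C=C/c2ccc(OC)cc2OCOC)c1O
F7 | step 10 | (2RS)-5-methoxy-7-(methoxymethoxy)-2-[4-methoxy-2-(methoxymethoxy)phenyl]-8-[(2R)-5-methyl-2-(prop-1-en-2-yl)hex-4-en-1-yl]-2,3-dihydro-4H-chromen-4-one | C=C(C)[C@H](CC=C(C)C)Cc1c(OCOC)cc(OC)c2c1OC(c1ccc(OC)cc1OCOC)CC2=O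
F8 | step 10 | (2R,4R)-5-methoxy-7-(methoxymethoxy)-2-[4-methoxy-2-(methoxymethoxy)phenyl]-8-[(2R)-5-methyl-2-(prop-1-en-2-yl)hex-4-en-1-yl]-3,4-dihydro-2H-chromen-4-ol | C=C(C)[C@H](CC=C(C)C)Cc1c(OCOC)cc(OC)c2c1O[C@@H](c1ccc(OC)cc1OCOC)C[C@H]2O
F9 | step 2 | 5-methoxy-7-(methoxymethoxy)-4H-chromen-4-one | COCOc1cc(OC)c2c(c1)occc2=O
F10 | step 2 | 8-iodo-5-methoxy-7-(methoxymethoxy)-4H-chromen-4-one | COCOc1cc(OC)c2c(c1I)occc2=O
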